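**Plan**

1. Feature used: in each flavanone half the ring oxygen (O1, O1'') is an aryl ether oxygen that ties a secondary benzylic carbon (C2, C2'') to an aryl carbon (C8a of ring A, C8a'' of ring D). Each pyran ring (ring C: O1, C2, C3, C4, C4a, C8a; ring F: its double-primed counterpart) can therefore be closed at the aryl carbon by an alcohol of fixed configuration. The retrosynthesis first returns both C4 ketones to exocyclic methylenes and the free phenols to methyl ethers (O5, O5'') and a benzyl ether (O4'''), then cuts O1–C8a and O1''–C8a'' to an open-chain bis(ortho-bromoaryl) diol.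
2. Further cuts: C2–C3 and C2''–C3'' (two allylborations of aryl aldehydes by 2-arylallyl pinacolboronates); the diaryl ether bond O–C4' (SNAr on 4-fluorobenzonitrile, the nitrile being the latent ring B aldehyde); and C4–C4a and C4''–C4a'' (Friedel–Crafts acylation ortho to bromine with acetoxyacetyl chloride, which brings in the allylic oxygen so that no electron-rich styrene has to be halogenated).
3. Forward order: ring A boronate (steps 1–3); diaryl ether and ring D boronate (steps 4–7); chain joined to the ring E aldehyde (step 8); nitrile to aldehyde (step 9); chain joined to the ring A boronate (step 10); rings C and F closed together (step 11); both methylenes cleaved to ketones (step 12); benzyl and peri methyl groups removed (step 13).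
4. Stereochemistry: C2'' (step 8) and C2 (step 10) are each set as S by catalyst control in a chiral-phosphoric-acid-catalysed allylboration. Both are carried unchanged to the target because no later step breaks a bond at either carbinol carbon.

Key step: step 11

Assumption: (S)-TRIP, (S)-3,3'-bis(2,4,6-triisopropylphenyl)-1,1'-binaphthyl-2,2'-diyl hydrogen phosphate, is taken to expose the Si face of an aromatic aldehyde, as the mirror image of the (R)-TRIP/benzaldehyde case that leads to the R homoallylic alcohol; with OH > aryl > CH2 > H this face gives the S carbinol.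

**Route**

Step 1
Reactants: 1 1-bromo-3,5-dimethoxybenzene; 2 acetoxyacetyl chloride
Product: 3 2-(2-bromo-4,6-dimethoxyphenyl)-2-oxoethyl acetate
Conditions: AlCl3 (2.2 equiv), CH2Cl2, 0 °C
Reagents that add atoms: none
Why: Friedel–Crafts acylation, in which 5-substituted 1,3-dimethoxybenzenes are attacked para to one methoxy group and ortho to the other, here at the carbon next to bromine, while the low temperature and cold quench should spare the methyl ether ortho to the new ketone from chelation-assisted cleavage.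

Step 2
Reactants: 3 2-(2-bromo-4,6-dimethoxyphenyl)-2-oxoethyl acetate
Product: 4 2-(2-bromo-4,6-dimethoxyphenyl)prop-2-en-1-yl acetate
Conditions: Zn, CH2Br2, TiCl4, THF/CH2Cl2, 0 °C → rt
Reagents that add atoms: dibromomethane, BrCBr
Why: Takai–Lombardo methylenation, whose weakly basic geminal dimetal reagent adds to hindered and enolisable ketones where a phosphorus ylide would deprotonate the α-acetoxy ketone, and which leaves the acetate and the aryl bromide alone.

Step 3
Reactants: 4 2-(2-bromo-4,6-dimethoxyphenyl)prop-2-en-1-yl acetate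
Product: 5 2-[2-(2-bromo-4,6-dimethoxyphenyl)prop-2-en-1-yl]-4,4,5,5-tetramethyl-1,3,2-dioxaborolane
Conditions: B2pin2, Pd2(dba)3 (2.5 mol%), DMSO, 50 °C
Reagents that add atoms: bis(pinacolato)diboron, CC1(C)OB(OC1(C)C)B1OC(C)(C)C(C)(C)O1
Why: Miyaura-type borylation of an allylic acetate, in which phosphine-free zerovalent palladium ionises the acetate to a π-allyl complex that B2pin2 borylates, a path expected to be much faster at 50 °C than insertion into the electron-rich, ortho-substituted aryl bromide; both allyl termini of the 2-aryl system give the same boronate.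

Step 4
Reactants: 6 4-bromo-2,6-dimethoxyphenol; 7 4-fluorobenzonitrile
Product: 8 4-(4-bromo-2,6-dimethoxyphenoxy)benzonitrile
Conditions: K2CO3, DMSO, 110 °C
Reagents that add atoms: none
Why: SNAr, in which the phenoxide of 6 displaces fluoride para to the nitrile through a Meisenheimer adduct, a reaction type established for 2,6-dimethoxyphenols, while the unactivated aryl bromide stays inert.

Step 5
Reactants: 8 4-(4-bromo-2,6-dimethoxyphenoxy)benzonitrile; 2 acetoxyacetyl chloride
Product: 9 2-[6-bromo-3-(4-cyanophenoxy)-2,4-dimethoxyphenyl]-2-oxoethyl acetate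
Conditions: AlCl3 (3 equiv), CH2Cl2, 0 °C → rt
Reagents that add atoms: none
Why: Friedel–Crafts acylation, for which only the two equivalent positions of the trioxygenated ring (ortho to bromine, ortho and para to methoxy) are open and activated, whereas the cyanophenyl ring is deactivated further by AlCl3 bound to the nitrile, so a single ketone ortho to bromine is expected.

Step 6
Reactants: 9 2-[6-bromo-3-(4-cyanophenoxy)-2,4-dimethoxyphenyl]-2-oxoethyl acetate
Product: 10 2-[6-bromo-3-(4-cyanophenoxy)-2,4-dimethoxyphenyl]prop-2-en-1-yl acetate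
Conditions: Zn, CH2Br2, TiCl4, THF/CH2Cl2, 0 °C → rt
Reagents that add atoms: dibromomethane, BrCBr
Why: Takai–Lombardo methylenation as in step 2, with the nitrile, the acetate and the aryl bromide expected to be inert to the Zn/CH2Br2/TiCl4 reagent.

Step 7
Reactants: 10 2-[6-bromo-3-(4-cyanophenoxy)-2,4-dimethoxyphenyl]prop-2-en-1-yl acetate
Product: 11 4-{4-bromo-2,6-dimethoxy-3-[3-(4,4,5,5-tetramethyl-1,3,2-dioxaborolan-2-yl)prop-1-en-2-yl]phenoxy}benzonitrile
Conditions: B2pin2, Pd2(dba)3 (2.5 mol%), DMSO, 50 °C
Reagents that add atoms: bis(pinacolato)diboron, CC1(C)OB(OC1(C)C)B1OC(C)(C)C(C)(C)O1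
Why: Miyaura-type allylic borylation as in step 3, with the nitrile inert and the aryl bromide expected to survive ligand-free zerovalent palladium at 50 °C.

Step 8
Reactants: 11 4-{4-bromo-2,6-dimethoxy-3-[3-(4,4,5,5-tetramethyl-1,3,2-dioxaborolan-2-yl)prop-1-en-2-yl]phenoxy}benzonitrile; 12 4-(benzyloxy)benzaldehyde
Product: 14 4-{3-[(4S)-4-[4-(benzyloxy)phenyl]-4-hydroxybut-1-en-2-yl]-4-bromo-2,6-dimethoxyphenoxy}benzonitrile, via pinacol borate ester 13 (not isolated)
Conditions: (S)-TRIP (5 mol%), 4 Å MS, toluene, −30 °C; then aq. NaHCO3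
Reagents that add atoms: none
Why: Chiral-phosphoric-acid-catalysed allylboration, in which the boronate adds through a closed chair transition state with allylic transposition (the boron-bearing carbon becomes the exocyclic methylene) and the acid, hydrogen-bonded to a boronate oxygen and the formyl hydrogen, exposes the Si face of the aldehyde, so that C2'' should be set as S.

Step 9
Reactants: 14 4-{3-[(4S)-4-[4-(benzyloxy)phenyl]-4-hydroxybut-1-en-2-yl]-4-bromo-2,6-dimethoxyphenoxy}benzonitrile
Product: 16 4-{3-[(4S)-4-[4-(benzyloxy)phenyl]-4-hydroxybut-1-en-2-yl]-4-bromo-2,6-dimethoxyphenoxy}benzaldehyde, via aluminium aldimine 15 (not isolated)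
Conditions: i-Bu2AlH (2.5 equiv), CH2Cl2, −78 °C; then aq. KNaC4H4O6, rt
Reagents that add atoms: water, O (supplies the aldehyde oxygen at work-up)
Why: Partial reduction of a nitrile with i-Bu2AlH, in which one equivalent is spent on the hydroxyl group and a second adds once to the nitrile to give an aluminium aldimine that resists further hydride and is hydrolysed to the aldehyde on work-up, leaving the carbinol centre, the alkene, the aryl bromide and the benzyl ether untouched.

Step 10
Reactants: 16 4-{3-[(4S)-4-[4-(benzyloxy)phenyl]-4-hydroxybut-1-en-2-yl]-4-bromo-2,6-dimethoxyphenoxy}benzaldehyde; 5 2-[2-(2-bromo-4,6-dimethoxyphenyl)prop-2-en-1-yl]-4,4,5,5-tetramethyl-1,3,2-dioxaborolane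
Product: 18 (1S)-1-[4-(benzyloxy)phenyl]-3-{6-bromo-3-[4-[(1S)-3-(2-bromo-4,6-dimethoxyphenyl)-1-hydroxybut-3-en-1-yl]phenoxy]-2,4-dimethoxyphenyl}but-3-en-1-ol, via pinacol borate ester 17 (not isolated)
Conditions: (S)-TRIP (10 mol%), 4 Å MS, toluene, −30 °C; then aq. NaHCO3
Reagents that add atoms: none
Why: Second chiral-phosphoric-acid-catalysed allylboration, in which the same catalyst-controlled Si-face addition should set C2 as S independently of the remote C2'' centre, so that the minor enantiomer from step 8 is carried into a diastereomer, while the free hydroxyl group does not react with a pinacol boronate.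

Step 11
Reactants: 18 (1S)-1-[4-(benzyloxy)phenyl]-3-{6-bromo-3-[4-[(1S)-3-(2-bromo-4,6-dimethoxyphenyl)-1-hydroxybut-3-en-1-yl]phenoxy]-2,4-dimethoxyphenyl}but-3-en-1-ol
Product: 21 (2S)-2-[4-({(2S)-2-[4-(benzyloxy)phenyl]-5,7-dimethoxy-4-methylidene-3,4-dihydro-2H-chromen-6-yl}oxy)phenyl]-5,7-dimethoxy-4-methylidene-3,4-dihydro-2H-chromene, via ring-C-closed bromo alcohol 19 (not isolated), via ring-F-closed bromo alcohol 20 (not isolated)
Conditions: Pd(OAc)2 (10 mol%), 2-(di-tert-butylphosphino)-1,1'-binaphthyl (12 mol%), Cs2CO3 (4 equiv), toluene, 70 °C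
Reagents that add atoms: none
Why: Zerovalent palladium, formed in the flask from Pd(OAc)2 and the phosphine, inserts into each aryl C–Br bond, Cs2CO3 turns the neighbouring secondary alcohol into an alkoxide that replaces bromide on divalent palladium, and C–O reductive elimination then forms O1–C8a and O1''–C8a''. The closest known reaction is the Buchwald–Hartwig-type intramolecular etherification of ortho-bromoaryl alkanols bearing secondary hydroxyl groups, which gives chromans. Ring C (O1, C2, C3, C4, C4a, C8a) and ring F (O1'', C2'', C3'', C4'', C4a'', C8a'') each close as a six-membered aryl ether by reductive elimination from a seven-membered oxapalladacycle, that is, by aryl C–O bond formation at the ring-fusion carbon. No stereocentre is created, and C2 and C2'' should keep the S configuration from steps 10 and 8 because only the O–H bond of each carbinol is broken. The step needs C–O reductive elimination to outrun β-hydride elimination of the benzylic alkoxide, which the bulky, electron-rich di-tert-butylbiarylphosphine should ensure by keeping palladium low-coordinate, and it needs each alcohol to find its own bromide, which the four-atom tether guarantees since only the six-membered closure is within reach. The C4 and C4'' methylenes cannot insert into the adjacent arylpalladium (a four-membered ring would result) and, unlike the ketones they stand for, offer no path to retro-aldol cleavage or elimination under carbonate base.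

Step 12
Reactants: 21 (2S)-2-[4-({(2S)-2-[4-(benzyloxy)phenyl]-5,7-dimethoxy-4-methylidene-3,4-dihydro-2H-chromen-6-yl}oxy)phenyl]-5,7-dimethoxy-4-methylidene-3,4-dihydro-2H-chromene
Product: 23 (2S)-2-[4-({(2S)-2-[4-(benzyloxy)phenyl]-5,7-dimethoxy-4-oxo-3,4-dihydro-2H-chromen-6-yl}oxy)phenyl]-5,7-dimethoxy-2,3-dihydro-4H-chromen-4-one, via bis(1,2-diol) 22 (not isolated)
Conditions: OsO4 (5 mol%), NaIO4 (8 equiv), 2,6-lutidine, dioxane/H2O 3:1, rt
Reagents that add atoms: osmium tetroxide, O=[Os](=O)(=O)=O (delivers both ketone oxygens; it is regenerated by sodium periodate, [Na+].[O-]I(=O)(=O)=O, the ultimate oxygen source)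
Why: Lemieux–Johnson oxidation, in which OsO4 dihydroxylates the two 1,1-disubstituted exocyclic alkenes, the only alkenes present, and NaIO4 cleaves each diol to the aryl ketone and formaldehyde under lutidine-buffered, near-neutral conditions that should neither open the flavanone rings nor attack the electron-rich arenes as ozone might.

Step 13
Reactants: 23 (2S)-2-[4-({(2S)-2-[4-(benzyloxy)phenyl]-5,7-dimethoxy-4-oxo-3,4-dihydro-2H-chromen-6-yl}oxy)phenyl]-5,7-dimethoxy-2,3-dihydro-4H-chromen-4-one
Product: 25 7,7''-di-O-methyltetrahydrohinokiflavone, via tris(dichloroboryl) ether 24 (not isolated)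
Conditions: BCl3 (8 equiv), C6HMe5 (4 equiv), CH2Cl2, −78 → 0 °C; then H2O
Reagents that add atoms: none
Why: Chelation-controlled ether cleavage with BCl3, which binds each C4 carbonyl together with the peri methoxy oxygen so that chloride removes only the C5 and C5'' methyl groups, while the benzyl ether is cleaved through a benzyl cation that pentamethylbenzene traps; the non-chelated C7 and C7'' methyl ethers, the diaryl ether and the C2 centres should persist at or below 0 °C.

**Compound list**

1 | 1-bromo-3,5-dimethoxybenzene | COc1cc(Br)cc(OC)c1 | starting material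
2 | acetoxyacetyl chloride | CC(=O)OCC(=O)Cl | starting material
3 | 2-(2-bromo-4,6-dimethoxyphenyl)-2-oxoethyl acetate | COc1cc(OC)c(C(=O)COC(C)=O)c(Br)c1 | intermediate
4 | 2-(2-bromo-4,6-dimethoxyphenyl)prop-2-en-1-yl acetate | COc1cc(OC)c(C(=C)COC(C)=O)c(Br)c1 | intermediate
5 | 2-[2-(2-bromo-4,6-dimethoxyphenyl)prop-2-en-1-yl]-4,4,5,5-tetramethyl-1,3,2-dioxaborolane (ring A allylboronate) | COc1cc(OC)c(C(=C)CB2OC(C)(C)C(C)(C)O2)c(Br)c1 | intermediate
6 | 4-bromo-2,6-dimethoxyphenol | COc1cc(Br)cc(OC)c1O | starting material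
7 | 4-fluorobenzonitrile | N#Cc1ccc(F)cc1 | starting material
8 | 4-(4-bromo-2,6-dimethoxyphenoxy)benzonitrile | COc1cc(Br)cc(OC)c1Oc1ccc(C#N)cc1 | intermediate
9 | 2-[6-bromo-3-(4-cyanophenoxy)-2,4-dimethoxyphenyl]-2-oxoethyl acetate | COc1cc(Br)c(C(=O)COC(C)=O)c(OC)c1Oc1ccc(C#N)cc1 | intermediate
10 | 2-[6-bromo-3-(4-cyanophenoxy)-2,4-dimethoxyphenyl]prop-2-en-1-yl acetate | COc1cc(Br)c(C(=C)COC(C)=O)c(OC)c1Oc1ccc(C#N)cc1 | intermediate
11 | 4-{4-bromo-2,6-dimethoxy-3-[3-(4,4,5,5-tetramethyl-1,3,2-dioxaborolan-2-yl)prop-1-en-2-yl]phenoxy}benzonitrile (ring D allylboronate) | COc1cc(Br)c(C(=C)CB2OC(C)(C)C(C)(C)O2)c(OC)c1Oc1ccc(C#N)cc1 | intermediate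
12 | 4-(benzyloxy)benzaldehyde | O=Cc1ccc(OCc2ccccc2)cc1 | starting material
13 | O-pinacolboryl ether of 14 (S carbinol; hydrolysed at work-up) | COc1cc(Br)c(C(=C)C[C@H](OB2OC(C)(C)C(C)(C)O2)c2ccc(OCc3ccccc3)cc2)c(OC)c1Oc1ccc(C#N)cc1 | intermediate
14 | 4-{3-[(4S)-4-[4-(benzyloxy)phenyl]-4-hydroxybut-1-en-2-yl]-4-bromo-2,6-dimethoxyphenoxy}benzonitrile | COc1cc(Br)c(C(=C)C[C@H](O)c2ccc(OCc3ccccc3)cc2)c(OC)c1Oc1ccc(C#N)cc1 | intermediate
15 | O-diisobutylaluminium alkoxide and N-diisobutylaluminium aldimine derived from 14 (S carbinol; hydrolysed at work-up) | COc1cc(Br)c(C(=C)C[C@H](O[Al](CC(C)C)CC(C)C)c2ccc(OCc3ccccc3)cc2)c(OC)c1Oc1ccc(C=N[Al](CC(C)C)CC(C)C)cc1 | intermediate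
16 | 4-{3-[(4S)-4-[4-(benzyloxy)phenyl]-4-hydroxybut-1-en-2-yl]-4-bromo-2,6-dimethoxyphenoxy}benzaldehyde | COc1cc(Br)c(C(=C)C[C@H](O)c2ccc(OCc3ccccc3)cc2)c(OC)c1Oc1ccc(C=O)cc1 | intermediate
17 | O-pinacolboryl ether of 18 at the newly formed C2 carbinol (both carbinols S; hydrolysed at work-up) | COc1cc(OC)c(C(=C)C[C@H](OB2OC(C)(C)C(C)(C)O2)c2ccc(Oc3c(OC)cc(Br)c(C(=C)C[C@H](O)c4ccc(OCc5ccccc5)cc4)c3OC)cc2)c(Br)c1 | intermediate
18 | (1S)-1-[4-(benzyloxy)phenyl]-3-{6-bromo-3-[4-[(1S)-3-(2-bromo-4,6-dimethoxyphenyl)-1-hydroxybut-3-en-1-yl]phenoxy]-2,4-dimethoxyphenyl}but-3-en-1-ol (bis-bromide diol, both carbinols S) | COc1cc(OC)c(C(=C)C[C@H](O)c2ccc(Oc3c(OC)cc(Br)c(C(=C)C[C@H](O)c4ccc(OCc5ccccc5)cc4)c3OC)cc2)c(Br)c1 | intermediate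
19 | monocyclised bromo alcohol with ring C closed (2S chroman; S carbinol on the ring D side) | COc1cc(OC)c2c(c1)O[C@H](c1ccc(Oc3c(OC)cc(Br)c(C(=C)C[C@H](O)c4ccc(OCc5ccccc5)cc4)c3OC)cc1)CC2=C | intermediate
20 | monocyclised bromo alcohol with ring F closed (2''S chroman; S carbinol on the ring A side) | COc1cc(OC)c(C(=C)C[C@H](O)c2ccc(Oc3c(OC)cc4c(c3OC)C(=C)C[C@@H](c3ccc(OCc5ccccc5)cc3)O4)cc2)c(Br)c1 | intermediate
21 | (2S)-2-[4-({(2S)-2-[4-(benzyloxy)phenyl]-5,7-dimethoxy-4-methylidene-3,4-dihydro-2H-chromen-6-yl}oxy)phenyl]-5,7-dimethoxy-4-methylidene-3,4-dihydro-2H-chromene (bis(4-methyleneflavan), 2S,2''S) | COc1cc(OC)c2c(c1)O[C@H](c1ccc(Oc3c(OC)cc4c(c3OC)C(=C)C[C@@H](c3ccc(OCc5ccccc5)cc3)O4)cc1)CC2=C | intermediate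
22 | bis(4-hydroxy-4-hydroxymethyl)flavan tetraol from 21 (2S,2''S; mixture of epimers at C4 and C4'', centres that are destroyed in the same flask) | COc1cc(OC)c2c(c1)O[C@H](c1ccc(Oc3c(OC)cc4c(c3OC)C(O)(CO)C[C@@H](c3ccc(OCc5ccccc5)cc3)O4)cc1)CC2(O)CO | intermediate
23 | (2S)-2-[4-({(2S)-2-[4-(benzyloxy)phenyl]-5,7-dimethoxy-4-oxo-3,4-dihydro-2H-chromen-6-yl}oxy)phenyl]-5,7-dimethoxy-2,3-dihydro-4H-chromen-4-one (benzyl tetramethyl ether of the target skeleton) | COc1cc(OC)c2c(c1)O[C@H](c1ccc(Oc3c(OC)cc4c(c3OC)C(=O)C[C@@H](c3ccc(OCc5ccccc5)cc3)O4)cc1)CC2=O | intermediate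
24 | 5,5'',4'''-tris(O-dichloroboryl) derivative of 25 (2S,2''S; hydrolysed at work-up) | COc1cc(OB(Cl)Cl)c2c(c1)O[C@H](c1ccc(Oc3c(OC)cc4c(c3OB(Cl)Cl)C(=O)C[C@@H](c3ccc(OB(Cl)Cl)cc3)O4)cc1)CC2=O | intermediate
25 | 7,7''-di-O-methyltetrahydrohinokiflavone, (2S)-5-hydroxy-2-[4-({(2S)-5-hydroxy-2-(4-hydroxyphenyl)-7-methoxy-4-oxo-3,4-dihydro-2H-chromen-6-yl}oxy)phenyl]-7-methoxy-2,3-dihydro-4H-chromen-4-one | COc1cc(O)c2c(c1)O[C@H](c1ccc(Oc3c(OC)cc4c(c3O)C(=O)C[C@@H](c3ccc(O)cc3)O4)cc1)CC2=O | target

**Step count and risks**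

Total steps: 13. Longest linear sequence: 10 steps (steps 4–13, from 6 and 7); the ring A branch (steps 1–3) joins at step 10.

Steps most likely to fail:

Step 11. Several processes could divert the twofold closure. The benzylic palladium alkoxide may undergo β-hydride elimination, oxidising the carbinol to an aryl ketone with hydrodebromination. The homoallylic alkoxide may undergo retro-allylation, cleaving C2–C3. The catalyst may decay after the first ring closure. Palladium hydride may move the exocyclic double bonds into the rings, which would block step 12. The fallback closes the rings one at a time on mono-bromides and under copper catalysis, where an alkoxide has no ready β-hydride or retro-allylation path. It sets out from 14: an Ullmann-type etherification (CuI, 8-hydroxyquinoline, Cs2CO3, toluene, 110 °C) should give the ring-F-closed 4-methyleneflavan nitrile F1. Reduction with i-Bu2AlH, through the aluminium aldimine F2 (not isolated), should give the aldehyde F3. The (S)-TRIP-catalysed allylboration of F3 with 5 should give, through the pinacol borate ester F4 (not isolated), the ring-F-closed bromo alcohol 20, which is isolated this time. A second copper-catalysed etherification under the same conditions closes ring C and returns to the route at 21.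

Step 6 (its twin, step 2, is less encumbered and serves as the test bed). The ketone carbon lies between an ortho bromine and an ortho methoxy group that is itself buttressed by the aryloxy neighbour. Addition of the methylene reagent may therefore be slow, and the α-acetoxy ketone may instead enolise or lose its acetate reductively. The fallback brings in the alkene by cross-coupling, so that no addition to the hindered carbonyl is needed. It sets out from 8: iodination with N-iodosuccinimide and catalytic CF3CO2H in MeCN at the only activated ring position should give 4-(4-bromo-3-iodo-2,6-dimethoxyphenoxy)benzonitrile F5. A Stille coupling at the more reactive carbon–iodine bond with 2-(tributylstannyl)prop-2-en-1-ol (Pd(PPh3)4, CuI, CsF, DMF, 45 °C) should give the 2-arylallyl alcohol F6; the free alcohol is used so that zerovalent palladium meets no allylic acetate. Acetylation (Ac2O, pyridine, DMAP) returns to the route at 10.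

Step 10 (step 8 shares the issue). Facial selectivity may be poor: the boronate carries a bulky, twisted 2-aryl group, and the free hydroxyl group of 16 may compete for the phosphoric acid, so the uncatalysed background addition could erode the configuration at C2. The fallback sets both carbinols by reagent-controlled ketone reduction instead. It sets out from 16 and 5: uncatalysed allylboration (toluene, 40 °C) should give, after hydrolysis of the pinacol borate ester F7 (not isolated), the diol F8 as a mixture of epimers at the new carbinol. Dess–Martin oxidation (NaHCO3-buffered, CH2Cl2) of both carbinols should give the achiral bis(β,γ-unsaturated) diketone F9. A Corey–Bakshi–Shibata reduction with (R)-2-methyl-CBS-oxazaborolidine and catecholborane (toluene, −78 °C; aryl as the large group, hence S at both centres; non-basic, so the alkenes should not move into conjugation) should give, after hydrolysis of the bis(catecholborate) F10 (not isolated), the S,S diol and return to the route at 18.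

**Further compounds**

F1 | step 11 | 4-({(2S)-2-[4-(benzyloxy)phenyl]-5,7-dimethoxy-4-methylidene-3,4-dihydro-2H-chromen-6-yl}oxy)benzonitrile | COc1cc2c(c(OC)c1Oc1ccc(C#N)cc1)C(=C)C[C@@H](c1ccc(OCc3ccccc3)cc1)O2
F2 | step 11 | N-diisobutylaluminium aldimine derived from F1 (2S; not isolated) | COc1cc2c(c(OC)c1Oc1ccc(C=N[Al](CC(C)C)CC(C)C)cc1)C(=C)C[C@@H](c1ccc(OCc3ccccc3)cc1)O2
F3 | step 11 | 4-({(2S)-2-[4-(benzyloxy)phenyl]-5,7-dimethoxy-4-methylidene-3,4-dihydro-2H-chromen-6-yl}oxy)benzaldehyde | COc1cc2c(c(OC)c1Oc1ccc(C=O)cc1)C(=C)C[C@@H](c1ccc(OCc3ccccc3)cc1)O2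
F4 | step 11 | O-pinacolboryl ether of 20 (S carbinol, 2''S; not isolated) | COc1cc(OC)c(C(=C)C[C@H](OB2OC(C)(C)C(C)(C)O2)c2ccc(Oc3c(OC)cc4c(c3OC)C(=C)C[C@@H](c3ccc(OCc5ccccc5)cc3)O4)cc2)c(Br)c1
F5 | step 6 | 4-(4-bromo-3-iodo-2,6-dimethoxyphenoxy)benzonitrile | COc1cc(Br)c(I)c(OC)c1Oc1ccc(C#N)cc1
F6 | step 6 | 4-[4-bromo-3-(3-hydroxyprop-1-en-2-yl)-2,6-dimethoxyphenoxy]benzonitrile | COc1cc(Br)c(C(=C)CO)c(OC)c1Oc1ccc(C#N)cc1
F7 | step 10 | O-pinacolboryl ether of F8 at the new carbinol (that centre unassigned, the other S; not isolated) | COc1cc(OC)c(C(=C)CC(OB2OC(C)(C)C(C)(C)O2)c2ccc(Oc3c(OC)cc(Br)c(C(=C)C[C@H](O)c4ccc(OCc5ccccc5)cc4)c3OC)cc2)c(Br)c1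
F8 | step 10 | bis-bromide diol as a mixture of epimers at the carbinol next to ring B (the ring E carbinol S) | COc1cc(OC)c(C(=C)CC(O)c2ccc(Oc3c(OC)cc(Br)c(C(=C)C[C@H](O)c4ccc(OCc5ccccc5)cc4)c3OC)cc2)c(Br)c1
F9 | step 10 | 1-[4-(benzyloxy)phenyl]-3-{6-bromo-3-[4-[3-(2-bromo-4,6-dimethoxyphenyl)but-3-enoyl]phenoxy]-2,4-dimethoxyphenyl}but-3-en-1-one (achiral diketone) | COc1cc(OC)c(C(=C)CC(=O)c2ccc(Oc3c(OC)cc(Br)c(C(=C)CC(=O)c4ccc(OCc5ccccc5)cc4)c3OC)cc2)c(Br)c1
F10 | step 10 | bis(O-catecholboryl) ether of 18 (both carbinols S; not isolated) | COc1cc(OC)c(C(=C)C[C@H](OB2Oc3ccccc3O2)c2ccc(Oc3c(OC)cc(Br)c(C(=C)C[C@H](OB4Oc5ccccc5O4)c4ccc(OCc5ccccc5)cc4)c3OC)cc2)c(Br)c1
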